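**Retrosynthetic overview**

1. Target 17 ⇐ hydrogenolysis of its tridecabenzyl 8,8'-dibromide 16 ⇐ C4(upper)–C6(lower) bond by flavan-4-yl cation coupling of 15 with gallate 14; both halves come from one monomer, bromide 12.
2. 12 ⇐ 11 ⇐ racemic flavan-3-one 10: one hydrogenation with dynamic kinetic resolution sets C2 and C3 (2,3-cis) of every flavan unit.
3. 10 ⇐ spiro-dithianes 9 and 8 ⇐ one-pot [3+3] annulation of the dilithiated dithianyl carbinol 4 (O1–C2–C3, with C3 as acyl-anion carbon) with 2,4,6-trifluorobenzyl bromide 5 (C4 and ring A): C3–C4 by alkylation, O1–C8a by SNAr.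
4. Enabling feature: in ring C the carbinol carbon C3 lies between C2 and the benzylic C4, and ring A is a phloroglucinol whose oxygenated carbons C5, C7 and C8a are mutually meta, with C8a ortho to C4a. Ring A can therefore enter as a symmetric 2,4,6-trifluorobenzyl unit (either ortho fluorine becomes C8a–O1, the other two become the C5 and C7 ethers), and C3 can enter at the ketone level as a dithiane, which also makes C2–H labile for the later resolution.
5. Ring order: rings A, B and the galloyl ring are bought as benzene rings; ring C of both flavan units is closed in step 2; the dithiane is a temporary ring, removed in step 4.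

Key step: step 2

Assumption: the catalyst enantiomer written in step 5 is taken, by analogy with 2-arylcyclohexanones, to give the 2R,3R series; the first run is to be checked against 11 made by benzylation of natural (−)-epigallocatechin, and the mirror-image catalyst is used if the sense is opposite. Racemic compounds (4, 8, 9, 10) are written without stereo descriptors.

**Route**

Step 1
Reactants: 1 3,4,5-tris(benzyloxy)benzaldehyde; 2 1,3-dithiane
Product: 4 rac-(1,3-dithian-2-yl)[3,4,5-tris(benzyloxy)phenyl]methanol, via 2-lithio-1,3-dithiane 3 (not isolated)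
Conditions: n-BuLi, THF, −30 °C; then 1, −78 → 0 °C; H2O
Reagents that add atoms: none
Why: Corey–Seebach addition of a 2-lithio-1,3-dithiane to an aromatic aldehyde, compatible with aryl benzyl ethers; the new carbinol centre (future C2) is left racemic on purpose because it is fixed in step 5.

Step 2
Reactants: 4 rac-(1,3-dithian-2-yl)[3,4,5-tris(benzyloxy)phenyl]methanol; 5 2,4,6-trifluorobenzyl bromide
Product: 8 rac-5,7-difluoro-2-[3,4,5-tris(benzyloxy)phenyl]spiro[chromane-3,2'-[1,3]dithiane], via dilithio dianion 6 (not isolated), via C-benzylated lithium alkoxide 7 (not isolated)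
Conditions: n-BuLi (2.05 equiv), TMEDA, THF, −78 → −20 °C; 5 (1.05 equiv), −78 → 0 °C; then DMPU, 60 °C
Reagents that add atoms: none
Why: Proposed new method: two equivalents of n-BuLi should convert 4 into the O,C-dilithio species 6 (a β-oxido group, unlike a β-alkoxy group, cannot be eliminated), whose dithianyl carbanion attacks the benzylic bromide of 5 by SN2 to form C3–C4 (7); on warming with DMPU the remaining alkoxide O1 adds to an ortho C–F carbon activated by the two meta fluorines and expels fluoride (SNAr) to form O1–C8a. The closest known reaction types are the Corey–Seebach alkylation of 2-lithio-1,3-dithianes, the C-alkylation of β-oxido carbanions (Fráter–Seebach-type dianions) and alkoxide SNAr closure of chromans onto fluoroarenes; what is new is their union through a β-oxido dithianyl dianion. Ring C closes in a 6-exo-trig mode through a Meisenheimer adduct. No stereocentre is created: C2 is carried as the racemate and C3 is a non-stereogenic spiro carbon, both being fixed in step 5. The step needs C- before O-alkylation and ring closure through O1 only: the carbanion is by far the better nucleophile at −78 °C, the two ortho fluorines are equivalent by symmetry, and because C3 is a dithioketal there is neither a C3 oxygen that could close a five-membered ether nor an enolate that could give a benzofuran. Exactly two equivalents of base, consumed before 5 is added, should keep the acidic ring C–H of the trifluorophenyl group from being metalated.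

Step 3
Reactants: 8 rac-5,7-difluoro-2-[3,4,5-tris(benzyloxy)phenyl]spiro[chromane-3,2'-[1,3]dithiane]
Product: 9 rac-5,7-bis(benzyloxy)-2-[3,4,5-tris(benzyloxy)phenyl]spiro[chromane-3,2'-[1,3]dithiane]
Conditions: BnOH, NaH, NMP, 90 °C
Reagents that add atoms: benzyl alcohol, OCc1ccccc1
Why: double SNAr of the two remaining, mutually meta aryl fluorides by sodium benzyloxide in a dipolar aprotic solvent, the same reaction type that turns 1,3,5-trifluorobenzene into 1-fluoro-3,5-dialkoxybenzenes; the dithioketal and the non-acidic C2–H are inert to alkoxide.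

Step 4
Reactants: 9 rac-5,7-bis(benzyloxy)-2-[3,4,5-tris(benzyloxy)phenyl]spiro[chromane-3,2'-[1,3]dithiane]
Product: 10 rac-5,7-bis(benzyloxy)-2-[3,4,5-tris(benzyloxy)phenyl]chroman-3-one
Conditions: MeI, CaCO3, MeCN/THF/H2O, 45 °C
Reagents that add atoms: water, O
Why: alkylative dithioketal hydrolysis (S-methylation, thionium ion, attack of water) under carbonate-buffered conditions that spare benzyl ethers and electron-rich arenes; it unveils the C3 ketone and thereby makes C2–H acidic.

Step 5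
Reactants: 10 rac-5,7-bis(benzyloxy)-2-[3,4,5-tris(benzyloxy)phenyl]chroman-3-one
Product: 11 (2R,3R)-5,7-bis(benzyloxy)-2-[3,4,5-tris(benzyloxy)phenyl]chroman-3-ol
Conditions: H2 (50 atm), RuCl2[(R)-Xyl-SDP][(S,S)-DPEN] (0.5 mol %), t-BuOK (10 mol %), i-PrOH/THF, 25 °C
Reagents that add atoms: none
Why: Noyori-type asymmetric hydrogenation with dynamic kinetic resolution, known for configurationally labile α-aryl cyclic ketones: base equilibrates C2 through the enolate, the chiral ruthenium hydride should reduce one enantiomer faster and deliver hydride anti to the pseudo-equatorial C2 aryl group, so that C2 (R) and C3 (R, 2,3-cis) are set in one catalytic event.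

Step 6
Reactants: 11 (2R,3R)-5,7-bis(benzyloxy)-2-[3,4,5-tris(benzyloxy)phenyl]chroman-3-ol
Product: 12 (2R,3R)-8-bromo-5,7-bis(benzyloxy)-2-[3,4,5-tris(benzyloxy)phenyl]chroman-3-ol
Conditions: NBS (1.0 equiv), CH2Cl2, −78 → −20 °C
Reagents that add atoms: N-bromosuccinimide, O=C1CCC(=O)N1Br
Why: electrophilic aromatic bromination, which in 5,7-di-O-benzylflavan-3-ols goes to C8 (ortho to O1 and O7, less hindered than C6); the bromine blocks C8 in both coupling partners and is removed in step 10.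

Step 7
Reactants: 12 (2R,3R)-8-bromo-5,7-bis(benzyloxy)-2-[3,4,5-tris(benzyloxy)phenyl]chroman-3-ol; 13 3,4,5-tris(benzyloxy)benzoic acid
Product: 14 (2R,3R)-8-bromo-5,7-bis(benzyloxy)-2-[3,4,5-tris(benzyloxy)phenyl]chroman-3-yl 3,4,5-tris(benzyloxy)benzoate
Conditions: EDC·HCl, DMAP (cat.), CH2Cl2, 25 °C
Reagents that add atoms: none
Why: Steglich esterification of the axial 3-OH, which touches no stereocentre and puts the galloyl group on the future lower unit only.

Step 8
Reactants: 12 (2R,3R)-8-bromo-5,7-bis(benzyloxy)-2-[3,4,5-tris(benzyloxy)phenyl]chroman-3-ol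
Product: 15 (2R,3R,4S)-8-bromo-5,7-bis(benzyloxy)-4-(2-ethoxyethoxy)-2-[3,4,5-tris(benzyloxy)phenyl]chroman-3-ol
Conditions: DDQ, 2-ethoxyethanol, CH2Cl2, 25 °C
Reagents that add atoms: 2-ethoxyethanol, CCOCCO
Why: DDQ benzylic oxidation (hydride abstraction at C4 to a cation stabilized by ring A) with capture by the alcohol anti to the C2 aryl and C3 hydroxyl groups, which should give the 3,4-trans C4 ether.

Step 9
Reactants: 15 (2R,3R,4S)-8-bromo-5,7-bis(benzyloxy)-4-(2-ethoxyethoxy)-2-[3,4,5-tris(benzyloxy)phenyl]chroman-3-ol; 14 (2R,3R)-8-bromo-5,7-bis(benzyloxy)-2-[3,4,5-tris(benzyloxy)phenyl]chroman-3-yl 3,4,5-tris(benzyloxy)benzoate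
Product: 16 (2R,3R)-8-bromo-5,7-bis(benzyloxy)-6-[(2R,3R,4R)-8-bromo-5,7-bis(benzyloxy)-3-hydroxy-2-[3,4,5-tris(benzyloxy)phenyl]chroman-4-yl]-2-[3,4,5-tris(benzyloxy)phenyl]chroman-3-yl 3,4,5-tris(benzyloxy)benzoate
Conditions: TMSOTf (cat.), 4 Å molecular sieves, CH2Cl2, −78 → −40 °C; 14 in excess (2.5 equiv)
Reagents that add atoms: none
Why: Lewis-acid-mediated SN1 Friedel–Crafts alkylation by the flavan-4-yl cation: with C8 brominated in both partners only C6 of ring A of 14 is open, and attack anti to the C3 hydroxyl and C2 aryl groups should give the 3,4-trans bond (the C4 label reads R here and S in 17 only because bromine and benzyl groups change the CIP ranking).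

Step 10
Reactants: 16 (2R,3R)-8-bromo-5,7-bis(benzyloxy)-6-[(2R,3R,4R)-8-bromo-5,7-bis(benzyloxy)-3-hydroxy-2-[3,4,5-tris(benzyloxy)phenyl]chroman-4-yl]-2-[3,4,5-tris(benzyloxy)phenyl]chroman-3-yl 3,4,5-tris(benzyloxy)benzoate
Product: 17 (2R,3R)-5,7-dihydroxy-6-[(2R,3R,4S)-3,5,7-trihydroxy-2-(3,4,5-trihydroxyphenyl)chroman-4-yl]-2-(3,4,5-trihydroxyphenyl)chroman-3-yl 3,4,5-trihydroxybenzoate
Conditions: H2 (1 atm), Pd(OH)2/C, NaOAc, THF/MeOH/H2O, 25 °C
Reagents that add atoms: none
Why: catalytic hydrogenolysis of thirteen benzyl ethers and both aryl bromides in one operation, with acetate buffering the hydrogen bromide so that the acid-labile interflavan bond, the gallate ester and all five stereocentres should stay intact.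

**Compound list**

1 | 3,4,5-tris(benzyloxy)benzaldehyde | O=Cc1cc(OCc2ccccc2)c(OCc2ccccc2)c(OCc2ccccc2)c1 | starting material
2 | 1,3-dithiane | C1CSCSC1 | starting material
3 | 2-lithio-1,3-dithiane | [Li+].[CH-]1SCCCS1 | intermediate
4 | rac-(1,3-dithian-2-yl)[3,4,5-tris(benzyloxy)phenyl]methanol | OC(c1cc(OCc2ccccc2)c(OCc2ccccc2)c(OCc2ccccc2)c1)C1SCCCS1 | intermediate
5 | 2,4,6-trifluorobenzyl bromide | BrCc1c(F)cc(F)cc1F | starting material
6 | dilithium salt (O,C-dianion) of 4 | [Li+].[Li+].[O-]C(c1cc(OCc2ccccc2)c(OCc2ccccc2)c(OCc2ccccc2)c1)[C-]1SCCCS1 | intermediate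
7 | lithium rac-[2-(2,4,6-trifluorobenzyl)-1,3-dithian-2-yl][3,4,5-tris(benzyloxy)phenyl]methanolate | [Li+].[O-]C(c1cc(OCc2ccccc2)c(OCc2ccccc2)c(OCc2ccccc2)c1)C1(Cc2c(F)cc(F)cc2F)SCCCS1 | intermediate
8 | rac-5,7-difluoro-2-[3,4,5-tris(benzyloxy)phenyl]spiro[chromane-3,2'-[1,3]dithiane] | C1(c2cc(OCc3ccccc3)c(OCc3ccccc3)c(OCc3ccccc3)c2)Oc2cc(F)cc(F)c2CC12SCCCS2 | intermediate
9 | rac-5,7-bis(benzyloxy)-2-[3,4,5-tris(benzyloxy)phenyl]spiro[chromane-3,2'-[1,3]dithiane] | C1(c2cc(OCc3ccccc3)c(OCc3ccccc3)c(OCc3ccccc3)c2)Oc2cc(OCc3ccccc3)cc(OCc3ccccc3)c2CC12SCCCS2 | intermediate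
10 | rac-5,7-bis(benzyloxy)-2-[3,4,5-tris(benzyloxy)phenyl]chroman-3-one | O=C1Cc2c(OCc3ccccc3)cc(OCc3ccccc3)cc2OC1c1cc(OCc2ccccc2)c(OCc2ccccc2)c(OCc2ccccc2)c1 | intermediate
11 | (2R,3R)-5,7-bis(benzyloxy)-2-[3,4,5-tris(benzyloxy)phenyl]chroman-3-ol (penta-O-benzyl-epigallocatechin) | O[C@@H]1Cc2c(OCc3ccccc3)cc(OCc3ccccc3)cc2O[C@@H]1c1cc(OCc2ccccc2)c(OCc2ccccc2)c(OCc2ccccc2)c1 | intermediate
12 | (2R,3R)-8-bromo-5,7-bis(benzyloxy)-2-[3,4,5-tris(benzyloxy)phenyl]chroman-3-ol | O[C@@H]1Cc2c(OCc3ccccc3)cc(OCc3ccccc3)c(Br)c2O[C@@H]1c1cc(OCc2ccccc2)c(OCc2ccccc2)c(OCc2ccccc2)c1 | intermediate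
13 | 3,4,5-tris(benzyloxy)benzoic acid | OC(=O)c1cc(OCc2ccccc2)c(OCc2ccccc2)c(OCc2ccccc2)c1 | starting material
14 | (2R,3R)-8-bromo-5,7-bis(benzyloxy)-2-[3,4,5-tris(benzyloxy)phenyl]chroman-3-yl 3,4,5-tris(benzyloxy)benzoate | O=C(O[C@@H]1Cc2c(OCc3ccccc3)cc(OCc3ccccc3)c(Br)c2O[C@@H]1c1cc(OCc2ccccc2)c(OCc2ccccc2)c(OCc2ccccc2)c1)c1cc(OCc2ccccc2)c(OCc2ccccc2)c(OCc2ccccc2)c1 | intermediate
15 | (2R,3R,4S)-8-bromo-5,7-bis(benzyloxy)-4-(2-ethoxyethoxy)-2-[3,4,5-tris(benzyloxy)phenyl]chroman-3-ol (2,3-cis-3,4-trans) | CCOCCO[C@H]1c2c(OCc3ccccc3)cc(OCc3ccccc3)c(Br)c2O[C@H](c2cc(OCc3ccccc3)c(OCc3ccccc3)c(OCc3ccccc3)c2)[C@@H]1O | intermediate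
16 | (2R,3R)-8-bromo-5,7-bis(benzyloxy)-6-[(2R,3R,4R)-8-bromo-5,7-bis(benzyloxy)-3-hydroxy-2-[3,4,5-tris(benzyloxy)phenyl]chroman-4-yl]-2-[3,4,5-tris(benzyloxy)phenyl]chroman-3-yl 3,4,5-tris(benzyloxy)benzoate | O=C(O[C@@H]1Cc2c(c(Br)c(OCc3ccccc3)c([C@H]3c4c(OCc5ccccc5)cc(OCc5ccccc5)c(Br)c4O[C@H](c4cc(OCc5ccccc5)c(OCc5ccccc5)c(OCc5ccccc5)c4)[C@@H]3O)c2OCc2ccccc2)O[C@@H]1c1cc(OCc2ccccc2)c(OCc2ccccc2)c(OCc2ccccc2)c1)c1cc(OCc2ccccc2)c(OCc2ccccc2)c(OCc2ccccc2)c1 | intermediate
17 | epigallocatechin-(4β→6)-epigallocatechin 3-O-gallate (gallate on the lower unit), (2R,3R)-5,7-dihydroxy-6-[(2R,3R,4S)-3,5,7-trihydroxy-2-(3,4,5-trihydroxyphenyl)chroman-4-yl]-2-(3,4,5-trihydroxyphenyl)chroman-3-yl 3,4,5-trihydroxybenzoate | O=C(O[C@@H]1Cc2c(cc(O)c([C@H]3c4c(O)cc(O)cc4O[C@H](c4cc(O)c(O)c(O)c4)[C@@H]3O)c2O)O[C@@H]1c1cc(O)c(O)c(O)c1)c1cc(O)c(O)c(O)c1 | target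

**Step count and risks**

Total steps: 10. Longest linear sequence: 9 steps (steps 1–6, then 7 or 8, then 9 and 10).

Steps most likely to fail:

Step 2 (Proposed new method). What may go wrong: incomplete second deprotonation of 4, or metalation of the acidic ring C–H of the trifluorophenyl unit by unconsumed carbanion followed by loss of lithium fluoride to an aryne, in place of clean C-alkylation and ring closure. Fallback with known chemistry, setting out from 4 and 5 and returning at 8: 4 is oxidized with MnO2 to [3,4,5-tris(benzyloxy)phenyl](1,3-dithian-2-yl)methanone F1. Its stabilized enolate (NaH, DMF, 0 °C), which needs no organolithium, is C-benzylated with 5 to [2-(2,4,6-trifluorobenzyl)-1,3-dithian-2-yl][3,4,5-tris(benzyloxy)phenyl]methanone F2. Reduction with LiAlH4 gives rac-[2-(2,4,6-trifluorobenzyl)-1,3-dithian-2-yl][3,4,5-tris(benzyloxy)phenyl]methanol F3, the neutral form of 7. NaH in DMF then closes ring C by the same SNAr to give 8.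

Step 5. What may go wrong: epimerization at C2 slower than hydrogenation, so that the dynamic resolution collapses, or induction in the wrong sense. Fallback from 10, returning at 11: reduction with LiBH(s-Bu)3 at −78 °C (hydride anti to the C2 aryl group, the known way from flavan-3-ones to 2,3-cis-flavan-3-ols) should give the racemic cis alcohol, that is 11 together with its enantiomer (2S,3S)-5,7-bis(benzyloxy)-2-[3,4,5-tris(benzyloxy)phenyl]chroman-3-ol F4. The enantiomers are separated by preparative chromatography on a chiral stationary phase, and F4 is returned to racemic 10 by Swern oxidation and recycled.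

Step 9. What may go wrong: slow attack of the hindered C6 of 14, so that the cation from 15 is consumed by self-condensation through its own free C6 or by attack on a pyrogallol ring. Fallback from 15, returning at 16: 15 is converted with benzyl mercaptan and BF3·OEt2 at −78 °C into the 3,4-trans thioether (2R,3S,4S)-4-(benzylsulfanyl)-8-bromo-5,7-bis(benzyloxy)-2-[3,4,5-tris(benzyloxy)phenyl]chroman-3-ol F5, an electrophile that is stable to hard Lewis acids. F5 is then ionized slowly and selectively by thiophilic activation with AgBF4 in the presence of excess 14 to give 16.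

Further compounds
F1 | step 2 | [3,4,5-tris(benzyloxy)phenyl](1,3-dithian-2-yl)methanone | O=C(c1cc(OCc2ccccc2)c(OCc2ccccc2)c(OCc2ccccc2)c1)C1SCCCS1
F2 | step 2 | [2-(2,4,6-trifluorobenzyl)-1,3-dithian-2-yl][3,4,5-tris(benzyloxy)phenyl]methanone | O=C(c1cc(OCc2ccccc2)c(OCc2ccccc2)c(OCc2ccccc2)c1)C1(Cc2c(F)cc(F)cc2F)SCCCS1
F3 | step 2 | rac-[2-(2,4,6-trifluorobenzyl)-1,3-dithian-2-yl][3,4,5-tris(benzyloxy)phenyl]methanol | OC(c1cc(OCc2ccccc2)c(OCc2ccccc2)c(OCc2ccccc2)c1)C1(Cc2c(F)cc(F)cc2F)SCCCS1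
F4 | step 5 | (2S,3S)-5,7-bis(benzyloxy)-2-[3,4,5-tris(benzyloxy)phenyl]chroman-3-ol | O[C@H]1Cc2c(OCc3ccccc3)cc(OCc3ccccc3)cc2O[C@H]1c1cc(OCc2ccccc2)c(OCc2ccccc2)c(OCc2ccccc2)c1
F5 | step 9 | (2R,3S,4S)-4-(benzylsulfanyl)-8-bromo-5,7-bis(benzyloxy)-2-[3,4,5-tris(benzyloxy)phenyl]chroman-3-ol | c1ccccc1CS[C@H]1c2c(OCc3ccccc3)cc(OCc3ccccc3)c(Br)c2O[C@H](c2cc(OCc3ccccc3)c(OCc3ccccc3)c(OCc3ccccc3)c2)[C@@H]1O
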